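**Plan**
- Retrosynthesis: the two silyl ethers are cut first, then the C5–alkenyl bond (Suzuki–Miyaura) back to aryl bromide 14, then O1–C2 and C2–C3 of the dihydrofuran ring together in a [4+1] sense.
- Enabling feature (benzofuran numbering): C2 is a single carbon carrying H and the 3,4-dimethoxyphenyl group between O1 and C3, and O1–C7a–C3a–C3 is the four-atom array of an ortho-quinone methide of ring A. The ring is therefore quinone methide 11 plus benzylic sulfonium ylide 12.
- Forward: sulfone 5 (four steps from 5-bromo-o-vanillin) and sulfonium salt 10 (three steps from (2R,5R)-hexane-2,5-diol) meet in step 8, which closes the only new ring. The side chain is then joined at C5 and both silyl ethers are removed.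
- Stereochemistry: C2 comes from the ylide face left open by the twofold-symmetric (2S,5S)-thiolane, followed by inversion in the ring closure. C3 is set relative to C2 (trans) in the conjugate addition. The E-alkene comes from the boronate.

Key step: step 8

Assumption: the benzylide of trans-2,5-dimethylthiolane is taken to show a quinone methide the same face it shows aldehydes, where, as recalled, the (2R,5R)-sulfide leads to (S,S)-stilbene oxides. Because the aryl group outranks C3 at C2 of the dihydrobenzofuran, that face reads 2R there, so the (2S,5S)-sulfide, from (2R,5R)-hexane-2,5-diol, is used for the 2S target.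

**Route**

Step 1
Reactants: 1 5-bromo-2-hydroxy-3-methoxybenzaldehyde
Product: 2 4-bromo-2-ethenyl-6-methoxyphenol
Conditions: Ph3PCH3Br (2.5 equiv), KOtBu (2.5 equiv), THF, 0 °C to rt
Reagents that add atoms: methyltriphenylphosphonium bromide, C[P+](c1ccccc1)(c1ccccc1)c1ccccc1.[Br-]
Why: Wittig methylenation, in which the excess ylide first takes the phenol proton and the salicylaldehyde phenoxide still reacts with the unstabilised ylide to give the 2-vinylphenol.

Step 2
Reactants: 2 4-bromo-2-ethenyl-6-methoxyphenol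
Product: 3 racemic 1-(5-bromo-2-hydroxy-3-methoxyphenyl)ethane-1,2-diol
Conditions: OsO4 (2 mol %), NMO (1.3 equiv), acetone/H2O, rt
Reagents that add atoms: N-methylmorpholine N-oxide, C[N+]1([O-])CCOCC1; water, O
Why: Upjohn dihydroxylation adds two hydroxyls syn across the terminal alkene, and the benzylic stereocentre, formed racemic, is erased later in quinone methide 11.

Step 3
Reactants: 3 racemic 1-(5-bromo-2-hydroxy-3-methoxyphenyl)ethane-1,2-diol
Product: 4 racemic 4-bromo-2-[2-(tert-butyldiphenylsilyloxy)-1-hydroxyethyl]-6-methoxyphenol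
Conditions: TBDPSCl (1.05 equiv), imidazole (2.2 equiv), CH2Cl2/DMF, −10 to 0 °C
Reagents that add atoms: tert-butyl(chloro)diphenylsilane, CC(C)(C)[Si](Cl)(c1ccccc1)c1ccccc1
Why: Chemoselective silyl ether formation, in which the bulky silyl chloride should take the primary hydroxyl ahead of the secondary benzylic one and of the phenol (flanked by two ortho groups and hydrogen-bonded to the methoxy oxygen); this silyl group is chosen because it withstands the acid of step 4 and carbonate bases.

Step 4
Reactants: 4 racemic 4-bromo-2-[2-(tert-butyldiphenylsilyloxy)-1-hydroxyethyl]-6-methoxyphenol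
Product: 5 racemic 4-bromo-2-[2-(tert-butyldiphenylsilyloxy)-1-(4-methylphenylsulfonyl)ethyl]-6-methoxyphenol
Conditions: p-TolSO2H (2 equiv, freshly liberated from its sodium salt), CH2Cl2, rt
Reagents that add atoms: 4-methylbenzenesulfinic acid, Cc1ccc(S(=O)O)cc1
Why: Acid-mediated benzylic substitution (sulfinate exchange), in which the sulfinic acid activates the benzylic hydroxyl, the ortho-hydroxyl assists loss of water and the sulfinate adds through sulfur to give the more stable sulfone, the usual way to 2-(1-sulfonylalkyl)phenols.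

Step 5
Reactants: 6 (2R,5R)-hexane-2,5-diol
Product: 7 (2R,5R)-hexane-2,5-diyl dimethanesulfonate
Conditions: MsCl (2.4 equiv), Et3N (3 equiv), CH2Cl2, 0 °C
Reagents that add atoms: methanesulfonyl chloride, CS(=O)(=O)Cl
Why: Mesylation (O-sulfonylation) breaks no bond at the two stereocentres and turns both hydroxyls into leaving groups.

Step 6
Reactants: 7 (2R,5R)-hexane-2,5-diyl dimethanesulfonate
Product: 8 (2S,5S)-2,5-dimethylthiolane
Conditions: Na2S·9H2O (1.5 equiv), DMSO, rt
Reagents that add atoms: sodium sulfide, [Na+].[Na+].[S-2]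
Why: Double SN2 displacement by sulfide, the second a 5-exo-tet ring closure, inverts each centre, so the (2R,5R)-dimesylate should give the (2S,5S)-thiolane.

Step 7
Reactants: 8 (2S,5S)-2,5-dimethylthiolane; 9 4-(bromomethyl)-1,2-dimethoxybenzene (3,4-dimethoxybenzyl bromide)
Product: 10 (2S,5S)-1-(3,4-dimethoxybenzyl)-2,5-dimethylthiolan-1-ium tetrafluoroborate
Conditions: AgBF4 (1.0 equiv), CH2Cl2, 0 °C to rt, dark
Reagents that add atoms: silver tetrafluoroborate, [Ag+].F[B-](F)(F)F
Why: S-Alkylation of the thioether by the reactive benzylic bromide (sulfonium salt formation) is driven by precipitation of AgBr, and because the two sulfur lone pairs of the twofold-symmetric sulfide are equivalent only one sulfonium salt can form.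

Step 8
Reactants: 5 racemic 4-bromo-2-[2-(tert-butyldiphenylsilyloxy)-1-(4-methylphenylsulfonyl)ethyl]-6-methoxyphenol; 10 (2S,5S)-1-(3,4-dimethoxybenzyl)-2,5-dimethylthiolan-1-ium tetrafluoroborate
Product: 14 (2S,3R)-5-bromo-3-[(tert-butyldiphenylsilyloxy)methyl]-2-(3,4-dimethoxyphenyl)-7-methoxy-2,3-dihydrobenzofuran, via quinone methide 11 (not isolated), via sulfonium ylide 12 (not isolated), via phenoxide betaine 13 (not isolated)
Conditions: Cs2CO3 (3 equiv), 10 (1.5 equiv), MeCN/CH2Cl2, 0 °C to rt
Reagents that add atoms: none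
Why: Cs2CO3 deprotonates the phenol of 5, which expels toluenesulfinate to give quinone methide 11, and deprotonates salt 10 to the semi-stabilised ylide 12, whose carbon adds to the exocyclic carbon of 11 (C2–C3) and restores the aromaticity of ring A in betaine 13. The phenoxide of 13 then displaces the neutral sulfide 8 from the benzylic carbon in a 5-exo-tet SN2 closure (O1–C2), which forms the dihydrofuran ring. The closest known reaction type is the carbonate-mediated [4+1] annulation of sulfur ylides with ortho-quinone methides released from 2-(1-sulfonylalkyl)phenols, which gives trans-2,3-dihydrobenzofurans; here it is carried over to an aryl-substituted ylide from a chiral sulfide and a silyloxymethyl quinone methide, a pairing that has not been run before. C2 is controlled by the twofold-symmetric thiolane: only one sulfonium configuration exists, the ylide aryl group points away from the ring, the methyl group syn to the ylide carbon shields one face, and addition on the open face followed by inversion in the closure should give 2S, by analogy with the sense of epoxide formation from aldehydes with this class of ylide. C3 is set relative to C2 in the addition step, where the aryl group and the silyloxymethyl arm of the E-configured quinone methide stay apart, so that after inversion at C2 they end up trans (3R). The step needs conjugate addition to outrun both the 1,5-hydrogen shift of 11 to a silyl enol ether and the S-benzylation of sulfinate by 10; reversible re-addition of sulfinate keeps 11 at a low standing concentration, the benzylic ylide is a strong carbon nucleophile, and 10 is used in excess.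

Step 9
Reactants: 14 (2S,3R)-5-bromo-3-[(tert-butyldiphenylsilyloxy)methyl]-2-(3,4-dimethoxyphenyl)-7-methoxy-2,3-dihydrobenzofuran; 15 (E)-tert-butyldimethyl{[3-(4,4,5,5-tetramethyl-1,3,2-dioxaborolan-2-yl)prop-2-en-1-yl]oxy}silane
Product: 16 tert-butyl{[(2E)-3-{(2S,3R)-3-[(tert-butyldiphenylsilyloxy)methyl]-2-(3,4-dimethoxyphenyl)-7-methoxy-2,3-dihydrobenzofuran-5-yl}prop-2-en-1-yl]oxy}dimethylsilane
Conditions: 15 (1.3 equiv), PdCl2(dppf) (5 mol %), K2CO3 (3 equiv), 1,4-dioxane/H2O, 80 °C
Reagents that add atoms: none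
Why: Suzuki–Miyaura coupling of the aryl bromide with the (E)-alkenylboronic ester proceeds with retention of alkene geometry, and the mild carbonate base leaves both silyl ethers and the two ring stereocentres untouched.

Step 10
Reactants: 16 tert-butyl{[(2E)-3-{(2S,3R)-3-[(tert-butyldiphenylsilyloxy)methyl]-2-(3,4-dimethoxyphenyl)-7-methoxy-2,3-dihydrobenzofuran-5-yl}prop-2-en-1-yl]oxy}dimethylsilane
Product: 17 Hierochin B, (2E)-3-[(2S,3R)-2-(3,4-dimethoxyphenyl)-3-(hydroxymethyl)-7-methoxy-2,3-dihydrobenzofuran-5-yl]prop-2-en-1-ol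
Conditions: TBAF (3 equiv), THF, 0 °C to rt
Reagents that add atoms: none
Why: Fluoride-induced desilylation, driven by the strength of the Si–F bond, cleaves the allylic tert-butyldimethylsilyl ether and the primary tert-butyldiphenylsilyl ether in one operation without touching the benzylic ether stereocentres or the alkene.

**Compound list**
1 | 5-bromo-2-hydroxy-3-methoxybenzaldehyde (5-bromo-o-vanillin) | COc1cc(Br)cc(C=O)c1O | starting material
2 | 4-bromo-2-ethenyl-6-methoxyphenol | COc1cc(Br)cc(C=C)c1O | intermediate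
3 | racemic 1-(5-bromo-2-hydroxy-3-methoxyphenyl)ethane-1,2-diol | COc1cc(Br)cc(C(O)CO)c1O | intermediate
4 | racemic 4-bromo-2-[2-(tert-butyldiphenylsilyloxy)-1-hydroxyethyl]-6-methoxyphenol | COc1cc(Br)cc(C(O)CO[Si](c2ccccc2)(c3ccccc3)C(C)(C)C)c1O | intermediate
5 | racemic 4-bromo-2-[2-(tert-butyldiphenylsilyloxy)-1-(4-methylphenylsulfonyl)ethyl]-6-methoxyphenol | COc1cc(Br)cc(C(CO[Si](c2ccccc2)(c3ccccc3)C(C)(C)C)S(=O)(=O)c4ccc(C)cc4)c1O | intermediate
6 | (2R,5R)-hexane-2,5-diol | C[C@@H](O)CC[C@@H](C)O | starting material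
7 | (2R,5R)-hexane-2,5-diyl dimethanesulfonate | C[C@@H](OS(C)(=O)=O)CC[C@@H](C)OS(C)(=O)=O | intermediate
8 | (2S,5S)-2,5-dimethylthiolane | C[C@H]1CC[C@H](C)S1 | intermediate
9 | 4-(bromomethyl)-1,2-dimethoxybenzene (3,4-dimethoxybenzyl bromide) | COc1ccc(CBr)cc1OC | starting material
10 | (2S,5S)-1-(3,4-dimethoxybenzyl)-2,5-dimethylthiolan-1-ium tetrafluoroborate | C[C@H]1CC[C@H](C)[S+]1Cc2ccc(OC)c(OC)c2.F[B-](F)(F)F | intermediate
11 | (6E)-4-bromo-6-[2-(tert-butyldiphenylsilyloxy)ethylidene]-2-methoxycyclohexa-2,4-dien-1-one (ortho-quinone methide) | COC1=CC(Br)=C/C(=C\CO[Si](c2ccccc2)(c3ccccc3)C(C)(C)C)C1=O | intermediate (not isolated)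
12 | [(2S,5S)-2,5-dimethylthiolan-1-ium-1-yl](3,4-dimethoxyphenyl)methanide (sulfonium ylide) | C[C@H]1CC[C@H](C)[S+]1[CH-]c2ccc(OC)c(OC)c2 | intermediate (not isolated)
13 | 4-bromo-2-{(1R,2R)-3-(tert-butyldiphenylsilyloxy)-1-(3,4-dimethoxyphenyl)-1-[(2S,5S)-2,5-dimethylthiolan-1-ium-1-yl]propan-2-yl}-6-methoxyphenolate (betaine) | COc1ccc([C@H]([S+]2[C@@H](C)CC[C@@H]2C)[C@@H](CO[Si](c3ccccc3)(c4ccccc4)C(C)(C)C)c5cc(Br)cc(OC)c5[O-])cc1OC | intermediate (not isolated)
14 | (2S,3R)-5-bromo-3-[(tert-butyldiphenylsilyloxy)methyl]-2-(3,4-dimethoxyphenyl)-7-methoxy-2,3-dihydrobenzofuran | COc1ccc([C@H]2Oc3c(OC)cc(Br)cc3[C@@H]2CO[Si](c4ccccc4)(c5ccccc5)C(C)(C)C)cc1OC | intermediate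
15 | (E)-tert-butyldimethyl{[3-(4,4,5,5-tetramethyl-1,3,2-dioxaborolan-2-yl)prop-2-en-1-yl]oxy}silane | CC(C)(C)[Si](C)(C)OC/C=C/B1OC(C)(C)C(C)(C)O1 | starting material
16 | tert-butyl{[(2E)-3-{(2S,3R)-3-[(tert-butyldiphenylsilyloxy)methyl]-2-(3,4-dimethoxyphenyl)-7-methoxy-2,3-dihydrobenzofuran-5-yl}prop-2-en-1-yl]oxy}dimethylsilane | COc1ccc([C@H]2Oc3c(OC)cc(/C=C/CO[Si](C)(C)C(C)(C)C)cc3[C@@H]2CO[Si](c4ccccc4)(c5ccccc5)C(C)(C)C)cc1OC | intermediate
17 | Hierochin B, (2E)-3-[(2S,3R)-2-(3,4-dimethoxyphenyl)-3-(hydroxymethyl)-7-methoxy-2,3-dihydrobenzofuran-5-yl]prop-2-en-1-ol | COc1ccc([C@H]2Oc3c(OC)cc(/C=C/CO)cc3[C@@H]2CO)cc1OC | target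

**Step count**
Total: 10 steps. Longest linear sequence: 7 steps (steps 1, 2, 3, 4, 8, 9, 10).

**Steps most likely to fail**

Step 8. What may go wrong: the quinone methide may discriminate poorly between the two faces of ylide 12, or betaine formation may become partly reversible, so that 14 forms with too little enantiomeric purity. The fallback sets out from 9 and 5 and returns at 14; it keeps the annulation but takes the absolute configuration from a resolution. 3,4-Dimethoxybenzyl bromide 9 is S-alkylated onto tetrahydrothiophene (AgBF4, CH2Cl2) to give 1-(3,4-dimethoxybenzyl)thiolan-1-ium tetrafluoroborate F1. F1 and sulfone 5 under the Cs2CO3 conditions of step 8 should give racemic trans-5-bromo-3-[(tert-butyldiphenylsilyloxy)methyl]-2-(3,4-dimethoxyphenyl)-7-methoxy-2,3-dihydrobenzofuran F2. TBAF in THF should free racemic trans-[5-bromo-2-(3,4-dimethoxyphenyl)-7-methoxy-2,3-dihydrobenzofuran-3-yl]methanol F3. Esterification with (2S)-2-methoxy-2-phenylacetic acid (DCC, DMAP, CH2Cl2) should give two diastereomers, [(2S,3R)-5-bromo-2-(3,4-dimethoxyphenyl)-7-methoxy-2,3-dihydrobenzofuran-3-yl]methyl (2S)-2-methoxy-2-phenylacetate F4 and its (2R,3S)-configured diastereomer F5. These are to be separated by chromatography or crystallisation and assigned by the shielding pattern of the methoxyphenylacetate or by correlation with material from step 8. Methanolysis of F4 (K2CO3, MeOH) should release [(2S,3R)-5-bromo-2-(3,4-dimethoxyphenyl)-7-methoxy-2,3-dihydrobenzofuran-3-yl]methanol F6, which is silylated again (TBDPSCl, imidazole, CH2Cl2) to rejoin the route at 14.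

Step 4. What may go wrong: the β-silyloxy group slows loss of water from the benzylic position, so that cleavage of the silyl ether or a 1,2-hydride shift towards the arylacetaldehyde competes with capture by sulfinate. The fallback sets out from 4 and returns at 5; sulfur is brought in at the sulfide oxidation level with a much stronger nucleophile and oxidised afterwards. 4-Methylbenzenethiol with ZnI2 in CH2Cl2 at rt should convert 4 into racemic 4-bromo-2-[2-(tert-butyldiphenylsilyloxy)-1-(4-methylphenylsulfanyl)ethyl]-6-methoxyphenol F7, and mCPBA (2.2 equiv, CH2Cl2, 0 °C) should then oxidise the sulfide to sulfone 5.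

Step 3. What may go wrong: silylation of the phenol oxygen beside or instead of the primary hydroxyl, giving mixtures that are hard to separate. The fallback sets out from 3 and returns at 4; the selectivity is moved from the protection to a deprotection. Excess TBDPSCl with imidazole in DMF should silylate both the phenol and the primary hydroxyl to racemic 1-[5-bromo-2-(tert-butyldiphenylsilyloxy)-3-methoxyphenyl]-2-(tert-butyldiphenylsilyloxy)ethan-1-ol F8. KHF2 in MeOH at rt, which cleaves aryl silyl ethers and leaves alkyl silyl ethers alone, should then remove the phenolic silyl group to give 4.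

Further compounds
F1 | step 8 | 1-(3,4-dimethoxybenzyl)thiolan-1-ium tetrafluoroborate | COc1ccc(C[S+]2CCCC2)cc1OC.F[B-](F)(F)F
F2 | step 8 | racemic trans-5-bromo-3-[(tert-butyldiphenylsilyloxy)methyl]-2-(3,4-dimethoxyphenyl)-7-methoxy-2,3-dihydrobenzofuran (equal parts 2S,3R and 2R,3S) | COc1ccc([C@H]2Oc3c(OC)cc(Br)cc3[C@@H]2CO[Si](c4ccccc4)(c5ccccc5)C(C)(C)C)cc1OC.COc1ccc([C@@H]2Oc3c(OC)cc(Br)cc3[C@H]2CO[Si](c4ccccc4)(c5ccccc5)C(C)(C)C)cc1OC
F3 | step 8 | racemic trans-[5-bromo-2-(3,4-dimethoxyphenyl)-7-methoxy-2,3-dihydrobenzofuran-3-yl]methanol (equal parts 2S,3R and 2R,3S) | COc1ccc([C@H]2Oc3c(OC)cc(Br)cc3[C@@H]2CO)cc1OC.COc1ccc([C@@H]2Oc3c(OC)cc(Br)cc3[C@H]2CO)cc1OC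
F4 | step 8 | [(2S,3R)-5-bromo-2-(3,4-dimethoxyphenyl)-7-methoxy-2,3-dihydrobenzofuran-3-yl]methyl (2S)-2-methoxy-2-phenylacetate | COc1ccc([C@H]2Oc3c(OC)cc(Br)cc3[C@@H]2COC(=O)[C@@H](OC)c4ccccc4)cc1OC
F5 | step 8 | [(2R,3S)-5-bromo-2-(3,4-dimethoxyphenyl)-7-methoxy-2,3-dihydrobenzofuran-3-yl]methyl (2S)-2-methoxy-2-phenylacetate | COc1ccc([C@@H]2Oc3c(OC)cc(Br)cc3[C@H]2COC(=O)[C@@H](OC)c4ccccc4)cc1OC
F6 | step 8 | [(2S,3R)-5-bromo-2-(3,4-dimethoxyphenyl)-7-methoxy-2,3-dihydrobenzofuran-3-yl]methanol | COc1ccc([C@H]2Oc3c(OC)cc(Br)cc3[C@@H]2CO)cc1OC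
F7 | step 4 | racemic 4-bromo-2-[2-(tert-butyldiphenylsilyloxy)-1-(4-methylphenylsulfanyl)ethyl]-6-methoxyphenol | COc1cc(Br)cc(C(CO[Si](c2ccccc2)(c3ccccc3)C(C)(C)C)Sc4ccc(C)cc4)c1O
F8 | step 3 | racemic 1-[5-bromo-2-(tert-butyldiphenylsilyloxy)-3-methoxyphenyl]-2-(tert-butyldiphenylsilyloxy)ethan-1-ol | COc1cc(Br)cc(C(O)CO[Si](c2ccccc2)(c3ccccc3)C(C)(C)C)c1O[Si](c4ccccc4)(c5ccccc5)C(C)(C)C
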